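The target is cut at C3–C4: the C4 aryl ketone and the C3 carbinol of the pyranone (C) ring form an acyloin, and in the ring-opened form C2 is the enolisable α-carbon of an aldehyde. The key step exploits exactly this C4(=O)–C3(O)–C2(H) array: a chiral lithium phosphite turns an aroylsilane into a C4 acyl-anion equivalent that adds to the tethered, racemising C3 aldehyde, closing the C ring, forming C3–C4 and setting C2 and C3 (trans) in one operation. The precursor is a racemic 2-aryloxy-2-phenylacetaldehyde whose phloroglucinol ring carries two benzyl ethers and an ortho triethylsilyl ketone. Desilylation, acylation and hydrogenolysis finish the synthesis.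

Key step: step 8

Assumption: which antipode of the TADDOL-derived phosphite gives the (3R) carbinol in this new ring closure cannot be predicted, so the catalyst enantiomer used is the one that proves to deliver it; the target was checked as (2R,3R)-trans with a (2S)-acyl group, and 15 carries the same ring descriptors.

Step 1
Reactants: 1 2,4,6-trihydroxybenzaldehyde; 2 benzyl bromide
Product: 3 2,4-bis(benzyloxy)-6-hydroxybenzaldehyde
Conditions: BnBr (2.05 equiv), K2CO3 (2.2 equiv), DMF, 0 °C → rt
Reagents that add atoms: benzyl bromide (2), BrCc1ccccc1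
Why: Williamson etherification should take the 4-OH and one ortho OH, while the second ortho hydroxyl, held in a hydrogen bond to the formyl group, is the least nucleophilic and should stay free; the symmetry of 1 makes the two ortho positions equivalent.

Step 2
Reactants: 3 2,4-bis(benzyloxy)-6-hydroxybenzaldehyde; 4 methyl 2-bromo-2-phenylacetate (racemic)
Product: 5 methyl rac-2-[3,5-bis(benzyloxy)-2-formylphenoxy]-2-phenylacetate
Conditions: K2CO3 (1.5 equiv), DMF, rt
Reagents that add atoms: methyl 2-bromo-2-phenylacetate (4), COC(=O)C(Br)c1ccccc1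
Why: Williamson O-alkylation (SN2) of the salicylaldehyde-type phenoxide by an activated benzylic α-bromo ester forms O1–C2 and brings in C2 with its phenyl group and C3 at the ester level; the stereocentre is deliberately racemic.

Step 3
Reactants: 5 methyl rac-2-[3,5-bis(benzyloxy)-2-formylphenoxy]-2-phenylacetate; 6 propane-1,3-dithiol
Product: 7 methyl rac-2-[3,5-bis(benzyloxy)-2-(1,3-dithian-2-yl)phenoxy]-2-phenylacetate
Conditions: HS(CH2)3SH (1.2 equiv), BF3·OEt2 (0.3 equiv), CH2Cl2, 0 °C
Reagents that add atoms: propane-1,3-dithiol (6), SCCCS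
Why: Lewis-acid-catalysed dithioacetalisation converts the formyl group into the dithiane needed for umpolung; the ester, the benzyl ethers and the aryl alkyl ether should tolerate substoichiometric BF3 at 0 °C.

Step 4
Reactants: 7 methyl rac-2-[3,5-bis(benzyloxy)-2-(1,3-dithian-2-yl)phenoxy]-2-phenylacetate
Product: 8 rac-2-[3,5-bis(benzyloxy)-2-(1,3-dithian-2-yl)phenoxy]-2-phenylethan-1-ol
Conditions: LiAlH4 (1.0 equiv), THF, 0 °C; Fieser work-up
Reagents that add atoms: none
Why: LiAlH4 reduction of the ester to the primary alcohol is done here because the dithiane masks the formyl carbon and because the acidic ester α-hydrogen would not survive the lithiation that follows.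

Step 5
Reactants: 8 rac-2-[3,5-bis(benzyloxy)-2-(1,3-dithian-2-yl)phenoxy]-2-phenylethan-1-ol; 9 chlorotriethylsilane
Product: 12 rac-2-{3,5-bis(benzyloxy)-2-[2-(triethylsilyl)-1,3-dithian-2-yl]phenoxy}-2-phenylethan-1-ol, via dilithiated dithiane alkoxide 10 (not isolated), via bis-silylated dithiane 11 (not isolated)
Conditions: n-BuLi (2.2 equiv), THF, −78 → −25 °C; Et3SiCl (2.6 equiv), −78 °C → rt; then PPTS (cat.), MeOH, rt
Reagents that add atoms: chlorotriethylsilane (9), CC[Si](Cl)(CC)CC
Why: Corey–Seebach umpolung in which the lithium alkoxide formed first serves as a transient protecting group that cannot be eliminated, the 2-aryl-dithiane C–H (assisted by the ortho alkoxy groups) is the most acidic carbon acid left, C-silylation gives the masked acylsilane, and mild acidic methanolysis removes only the primary O-silyl group, so no fluoride is ever needed beside the C–Si bond.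

Step 6
Reactants: 12 rac-2-{3,5-bis(benzyloxy)-2-[2-(triethylsilyl)-1,3-dithian-2-yl]phenoxy}-2-phenylethan-1-ol
Product: 13 rac-[2,4-bis(benzyloxy)-6-(2-hydroxy-1-phenylethoxy)phenyl](triethylsilyl)methanone
Conditions: HgCl2 (2.2 equiv), CaCO3 (2.5 equiv), MeCN–H2O (4:1), rt, dark
Reagents that add atoms: water, O
Why: Hg(II)-assisted hydrolysis of the 2-silyl-1,3-dithiane is the standard unmasking of acylsilanes, and the carbonate buffer should keep the benzyl ethers, the free carbinol and the C–Si bond intact.

Step 7
Reactants: 13 rac-[2,4-bis(benzyloxy)-6-(2-hydroxy-1-phenylethoxy)phenyl](triethylsilyl)methanone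
Product: 14 rac-2-{3,5-bis(benzyloxy)-2-[(triethylsilyl)carbonyl]phenoxy}-2-phenylacetaldehyde
Conditions: Dess–Martin periodinane (1.3 equiv), CH2Cl2, 0 °C; crude aldehyde used at once
Reagents that add atoms: none
Why: Dess–Martin oxidation converts the primary alcohol into the aldehyde under near-neutral, non-nucleophilic conditions that acylsilanes tolerate; the free epimerisation of C2 in the product is intended.

Step 8
Reactants: 14 rac-2-{3,5-bis(benzyloxy)-2-[(triethylsilyl)carbonyl]phenoxy}-2-phenylacetaldehyde
Product: 15 (2R,3R)-5,7-bis(benzyloxy)-2-phenyl-3-[(triethylsilyl)oxy]chroman-4-one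
Conditions: the appropriate enantiomer of the TADDOL-derived cyclic H-phosphonate with 2-fluorophenyl groups (20 mol%), n-BuLi (18 mol%), THF, 0 °C → rt, slow addition of 14 (0.02 M)
Reagents that add atoms: none
Why: Proposed new method: the lithium phosphite adds to the acylsilane carbonyl (C4), a [1,2]-Brook shift moves silicon to oxygen, and the resulting α-silyloxy phosphonate carbanion attacks the tethered formyl carbon (C3); 1,4-transfer of silicon to the new alkoxide and loss of the phosphite then leave the C4 ketone and the C3 silyl ether and regenerate the catalyst. The closest known reaction type is the intermolecular, metallophosphite-catalysed enantioselective cross silyl benzoin of aryl acylsilanes with aldehydes; a ring-closing version on a racemising aldehyde is not established. The pyranone ring closes in a 6-exo-trig mode, C4 attacking the exocyclic C3=O. C3 is controlled by the chiral phosphorus unit carried on the attacking carbon, which selects the aldehyde face, and C2 is controlled by dynamic kinetic resolution: the substrate epimerises through its enolate, and the chair-like transition state with phenyl equatorial and trans to the C3 oxygen should be the only fast one. The step needs C2 epimerisation faster than closure and the acyl-anion role confined to the aryl carbonyl; the doubly activated C2–H (α to CHO, aryloxy and phenyl) secures the first, and the silicon on C4 secures the second, since only the acylsilane adduct can undergo Brook rearrangement while phosphite addition to the aldehyde is reversible. Once the ring is closed C2 is no longer α to a carbonyl group, so its configuration should be fixed.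

Step 9
Reactants: 15 (2R,3R)-5,7-bis(benzyloxy)-2-phenyl-3-[(triethylsilyl)oxy]chroman-4-one
Product: 16 (2R,3R)-5,7-bis(benzyloxy)-3-hydroxy-2-phenylchroman-4-one
Conditions: HF·pyridine, pyridine, THF, 0 °C
Reagents that add atoms: none
Why: Fluoride-mediated cleavage of the secondary triethylsilyl ether under buffered, non-basic conditions should free the 3-hydroxyl without enolisation at C3 or ring opening at C2, so both stereocentres are kept.

Step 10
Reactants: 16 (2R,3R)-5,7-bis(benzyloxy)-3-hydroxy-2-phenylchroman-4-one; 17 (S)-2-methylbutanoic acid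
Product: 18 (2R,3R)-5,7-bis(benzyloxy)-4-oxo-2-phenylchroman-3-yl (2S)-2-methylbutanoate
Conditions: DCC (1.3 equiv), DMAP (0.1 equiv), CH2Cl2, 0 °C
Reagents that add atoms: (S)-2-methylbutanoic acid (17), CC[C@H](C)C(=O)O
Why: Steglich esterification acylates the secondary α-ketol, and low temperature with only catalytic DMAP should preserve the chiral-pool α-stereocentre of the acid as well as C2 and C3.

Step 11
Reactants: 18 (2R,3R)-5,7-bis(benzyloxy)-4-oxo-2-phenylchroman-3-yl (2S)-2-methylbutanoate
Product: 19 (2R,3R)-5,7-dihydroxy-4-oxo-2-phenylchroman-3-yl (2S)-2-methylbutanoate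
Conditions: H2 (1 atm), 10% Pd/C, EtOAc, rt
Reagents that add atoms: none
Why: Catalytic hydrogenolysis removes both aryl benzyl ethers under neutral conditions in which the aryl ketone, the ester and the cyclic C2–O bond are normally retained and no stereocentre can epimerise.

Compound list

1 | 2,4,6-trihydroxybenzaldehyde | O=Cc1c(O)cc(O)cc1O | starting material
2 | benzyl bromide | BrCc1ccccc1 | starting material
3 | 2,4-bis(benzyloxy)-6-hydroxybenzaldehyde | O=Cc1c(O)cc(OCc2ccccc2)cc1OCc1ccccc1 | intermediate
4 | methyl 2-bromo-2-phenylacetate (racemic) | COC(=O)C(Br)c1ccccc1 | starting material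
5 | methyl rac-2-[3,5-bis(benzyloxy)-2-formylphenoxy]-2-phenylacetate | COC(=O)C(Oc1cc(OCc2ccccc2)cc(OCc2ccccc2)c1C=O)c1ccccc1 | intermediate
6 | propane-1,3-dithiol | SCCCS | starting material
7 | methyl rac-2-[3,5-bis(benzyloxy)-2-(1,3-dithian-2-yl)phenoxy]-2-phenylacetate | COC(=O)C(Oc1cc(OCc2ccccc2)cc(OCc2ccccc2)c1C1SCCCS1)c1ccccc1 | intermediate
8 | rac-2-[3,5-bis(benzyloxy)-2-(1,3-dithian-2-yl)phenoxy]-2-phenylethan-1-ol | OCC(Oc1cc(OCc2ccccc2)cc(OCc2ccccc2)c1C1SCCCS1)c1ccccc1 | intermediate
9 | chlorotriethylsilane | CC[Si](Cl)(CC)CC | starting material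
10 | dilithio derivative of 8 (lithium alkoxide, 2-lithio-1,3-dithiane) | [Li]OCC(Oc1cc(OCc2ccccc2)cc(OCc2ccccc2)c1C1([Li])SCCCS1)c1ccccc1 | intermediate
11 | rac-triethyl{2-[2,4-bis(benzyloxy)-6-{1-phenyl-2-[(triethylsilyl)oxy]ethoxy}phenyl]-1,3-dithian-2-yl}silane | CC[Si](CC)(CC)OCC(Oc1cc(OCc2ccccc2)cc(OCc2ccccc2)c1C1([Si](CC)(CC)CC)SCCCS1)c1ccccc1 | intermediate
12 | rac-2-{3,5-bis(benzyloxy)-2-[2-(triethylsilyl)-1,3-dithian-2-yl]phenoxy}-2-phenylethan-1-ol | OCC(Oc1cc(OCc2ccccc2)cc(OCc2ccccc2)c1C1([Si](CC)(CC)CC)SCCCS1)c1ccccc1 | intermediate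
13 | rac-[2,4-bis(benzyloxy)-6-(2-hydroxy-1-phenylethoxy)phenyl](triethylsilyl)methanone | OCC(Oc1cc(OCc2ccccc2)cc(OCc2ccccc2)c1C(=O)[Si](CC)(CC)CC)c1ccccc1 | intermediate
14 | rac-2-{3,5-bis(benzyloxy)-2-[(triethylsilyl)carbonyl]phenoxy}-2-phenylacetaldehyde | CC[Si](CC)(CC)C(=O)c1c(OCc2ccccc2)cc(OCc2ccccc2)cc1OC(C=O)c1ccccc1 | intermediate
15 | (2R,3R)-5,7-bis(benzyloxy)-2-phenyl-3-[(triethylsilyl)oxy]chroman-4-one | CC[Si](CC)(CC)O[C@H]1C(=O)c2c(OCc3ccccc3)cc(OCc3ccccc3)cc2O[C@@H]1c1ccccc1 | intermediate
16 | (2R,3R)-5,7-bis(benzyloxy)-3-hydroxy-2-phenylchroman-4-one | O[C@H]1C(=O)c2c(OCc3ccccc3)cc(OCc3ccccc3)cc2O[C@@H]1c1ccccc1 | intermediate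
17 | (S)-2-methylbutanoic acid | CC[C@H](C)C(=O)O | starting material
18 | (2R,3R)-5,7-bis(benzyloxy)-4-oxo-2-phenylchroman-3-yl (2S)-2-methylbutanoate | CC[C@H](C)C(=O)O[C@H]1C(=O)c2c(OCc3ccccc3)cc(OCc3ccccc3)cc2O[C@@H]1c1ccccc1 | intermediate
19 | (2R,3R)-5,7-dihydroxy-4-oxo-2-phenylchroman-3-yl (2S)-2-methylbutanoate | CC[C@H](C)C(=O)O[C@H]1C(=O)c2c(O)cc(O)cc2O[C@@H]1c1ccccc1 | target

Total step count: 11. Longest linear sequence: 11 steps (1 → 19); compounds 2, 4, 6, 9 and 17 are commercial.

Steps most likely to fail

1. Step 8 (Proposed new method). Deprotonation of the acidic aldehyde may drain the basic catalyst. The resulting enolate may add to the acylsilane carbonyl in a five-membered aldol closure. C2 may epimerise more slowly than the ring closes, which would erode the trans preference and the enantiomeric purity. Facial control by the phosphite may be weak in the intramolecular setting. The fallback uses known chemistry, sets out from 3 and comes back at 16. The phenol of 3 is protected with MOMCl/i-Pr2NEt to give 2,4-bis(benzyloxy)-6-(methoxymethoxy)benzaldehyde F1. Addition of (E)-2-phenylethenylmagnesium bromide (THF, −78 → 0 °C) gives rac-(E)-1-[2,4-bis(benzyloxy)-6-(methoxymethoxy)phenyl]-3-phenylprop-2-en-1-ol F2. MnO2 in CH2Cl2 oxidises this to the chalcone (E)-1-[2,4-bis(benzyloxy)-6-(methoxymethoxy)phenyl]-3-phenylprop-2-en-1-one F3. Juliá–Colonna epoxidation (poly-L-leucine, urea–H2O2, DBU, THF) should give the trans epoxide [2,4-bis(benzyloxy)-6-(methoxymethoxy)phenyl][(2R,3S)-3-phenyloxiran-2-yl]methanone F4. HCl in MeOH then removes the MOM group, and the liberated phenol should open the epoxide at the benzylic carbon with inversion to give the trans alcohol 16. The route continues with step 10.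

2. Step 5. Deprotonation of the dithiane, which is flanked by two ortho alkoxy groups, may be slow. Ring lithiation between two oxygen substituents or benzylic lithiation of an ether may then compete. The congested carbanion may also silylate sluggishly. The fallback sets out from 5 and comes back at 14, replacing steps 3–7 and forming the C–Si bond with nucleophilic instead of electrophilic silicon. Copper(I)-catalysed 1,2-addition of (triethylsilyl)pinacolborane to the formyl group of 5 (CuCl/NHC/NaOt-Bu cat., THF, then MeOH) should give methyl 2-{3,5-bis(benzyloxy)-2-[hydroxy(triethylsilyl)methyl]phenoxy}-2-phenylacetate F5. LiBH4 (THF, 0 °C) reduces the ester to 2-{3,5-bis(benzyloxy)-2-[hydroxy(triethylsilyl)methyl]phenoxy}-2-phenylethan-1-ol F6. Excess Dess–Martin periodinane then oxidises the α-silyl carbinol to the acylsilane and the primary alcohol to the aldehyde, which should give 14 directly.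

3. Step 10. Under carbodiimide/DMAP activation the α-stereocentre of the acid may partly epimerise through a ketene or acylpyridinium enolate. The amine base may also cause enolisation at C3 or reversible ring opening at C2 of the flavanone, and slow acylation of the hindered carbinol would favour both. The fallback sets out from 17 and 16 and comes back at 18. Acid 17 is dehydrated with DCC (0.5 equiv, CH2Cl2) to (2S)-2-methylbutanoic anhydride F7. This acylates 16 under Sc(OTf)3 catalysis (MeCN, −20 °C), a Lewis-acid activation that uses no base at all.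

Further compounds

F1 | step 8 | 2,4-bis(benzyloxy)-6-(methoxymethoxy)benzaldehyde | COCOc1cc(OCc2ccccc2)cc(OCc2ccccc2)c1C=O
F2 | step 8 | rac-(E)-1-[2,4-bis(benzyloxy)-6-(methoxymethoxy)phenyl]-3-phenylprop-2-en-1-ol | COCOc1cc(OCc2ccccc2)cc(OCc2ccccc2)c1C(O)/C=C/c1ccccc1
F3 | step 8 | (E)-1-[2,4-bis(benzyloxy)-6-(methoxymethoxy)phenyl]-3-phenylprop-2-en-1-one | COCOc1cc(OCc2ccccc2)cc(OCc2ccccc2)c1C(=O)/C=C/c1ccccc1
F4 | step 8 | [2,4-bis(benzyloxy)-6-(methoxymethoxy)phenyl][(2R,3S)-3-phenyloxiran-2-yl]methanone | COCOc1cc(OCc2ccccc2)cc(OCc2ccccc2)c1C(=O)[C@@H]1O[C@H]1c1ccccc1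
F5 | step 5 | methyl 2-{3,5-bis(benzyloxy)-2-[hydroxy(triethylsilyl)methyl]phenoxy}-2-phenylacetate (diastereomer mixture) | COC(=O)C(Oc1cc(OCc2ccccc2)cc(OCc2ccccc2)c1C(O)[Si](CC)(CC)CC)c1ccccc1
F6 | step 5 | 2-{3,5-bis(benzyloxy)-2-[hydroxy(triethylsilyl)methyl]phenoxy}-2-phenylethan-1-ol (diastereomer mixture) | OCC(Oc1cc(OCc2ccccc2)cc(OCc2ccccc2)c1C(O)[Si](CC)(CC)CC)c1ccccc1
F7 | step 10 | (2S)-2-methylbutanoic anhydride | CC[C@H](C)C(=O)OC(=O)[C@@H](C)CC
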